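Everything hangs on replacing the benzylic C7–OH bond by a C7–Si bond delivered from within. In the target, O9 of the hydroxymethyl group sits two carbons from C7 (the carbinol on ring A), with the ring B aryl ether on C8 between them, so a hydrosilane parked on O9 can reach C7 once C7=C8 is an enol ether. One rhodium–BINAP hydrosilylation then forms the C7–Si bond, closes a five-membered oxasilolane and sets C7 and C8 together by syn addition to an achiral alkene; oxidation later swaps Si for OH. The substrate is the dimethylsilyl ether of an (E)-2-aryloxy-3-arylallyl alcohol, ring A cis to CH2O, carrying benzyl and triisopropylsilyl protection.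

Key step: step 9

Atom labels: C7 is the benzylic carbon on ring A, C8 the carbon bearing the ether oxygen to ring B, C9 the CH2O carbon; the target is (7R,8R), the threo pair.
Abbreviations in names: ArA = 4-benzyloxy-3,5-dimethoxyphenyl; ArB = 2,6-dimethoxy-4-[3-(triisopropylsilyloxy)propyl]phenyl.
Assumption: the sense of face selection by BINAP on this alkene class is not established; the route is written for the ligand enantiomer that gives the (3R,4R) ring, to be identified in a first run.

Step 1
Reactants: 1 4-allyl-2,6-dimethoxyphenol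
Product: 3 dihydrosinapyl alcohol [4-(3-hydroxypropyl)-2,6-dimethoxyphenol], via borane adduct 2 (not isolated)
Conditions: 9-BBN-H (2.3 equiv), THF, 0 °C → rt; then aq. NaOH, 30% H2O2, 0 °C → rt
Reagents that add atoms: hydrogen peroxide, OO
Why: Brown hydroboration–oxidation; the bulky dialkylborane puts boron on the terminal carbon of the allyl group (one equivalent is taken up by the phenol as a borinate that the work-up cleaves) and alkaline peroxide replaces boron by hydroxyl.

Step 2
Reactants: 3 dihydrosinapyl alcohol
Product: 4 ArB–OH [2,6-dimethoxy-4-[3-(triisopropylsilyloxy)propyl]phenol]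
Conditions: iPr3SiCl (1.05 equiv), imidazole, CH2Cl2, 0 °C → rt
Reagents that add atoms: chlorotriisopropylsilane, CC(C)[Si](Cl)(C(C)C)C(C)C
Why: Silyl ether formation; the bulky chlorosilane takes the unhindered primary alcohol, while the phenol, flanked and hydrogen-bonded by two methoxy groups, should react far more slowly.

Step 3
Reactants: 5 methyl bis(2,2,2-trifluoroethyl)phosphonoacetate
Product: 6 methyl 2-diazo-2-[bis(2,2,2-trifluoroethoxy)phosphoryl]acetate
Conditions: 4-AcNHC6H4SO2N3, DBU, MeCN, 0 °C → rt
Reagents that add atoms: 4-acetamidobenzenesulfonyl azide, CC(=O)Nc1ccc(cc1)S(=O)(=O)N=[N+]=[N-]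
Why: Regitz diazo transfer; the methylene between the ester and the phosphoryl group is acidic enough for an amidine base to trigger transfer of the diazo group from the sulfonyl azide.

Step 4
Reactants: 4 ArB–OH; 6 diazo phosphonoacetate
Product: 7 methyl 2-(ArB-oxy)-2-[bis(2,2,2-trifluoroethoxy)phosphoryl]acetate (racemic)
Conditions: Rh2(OAc)4 (1 mol%), toluene, 80 °C, slow addition of 6
Reagents that add atoms: none
Why: Dirhodium carbenoid O–H insertion; the electrophilic carbenoid is trapped by the phenol oxygen and the oxonium ylide collapses by proton shift, so the hindered aryl–O–C8 bond is made without an SN2 step and before any lasting stereocentre exists.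

Step 5
Reactants: 8 syringaldehyde
Product: 9 ArA–CHO [4-benzyloxy-3,5-dimethoxybenzaldehyde]
Conditions: BnBr, K2CO3, DMF, 60 °C
Reagents that add atoms: benzyl bromide, BrCc1ccccc1
Why: Williamson ether synthesis on the acidic phenoxide para to the formyl group.

Step 6
Reactants: 7 aryloxy phosphonoacetate; 9 ArA–CHO
Product: 11 methyl (E)-3-ArA-2-(ArB-oxy)prop-2-enoate, via potassium phosphonate carbanion 10 (not isolated)
Conditions: KN(SiMe3)2, 18-crown-6, THF, −78 °C; then 9, −78 °C
Reagents that add atoms: none
Why: Still–Gennari variant of the Horner–Wadsworth–Emmons olefination; with trifluoroethyl phosphonate esters and a crown-complexed potassium counter-ion the first-formed adduct eliminates before it can equilibrate, which should place the ester cis to ring A, i.e. the (E) enol ether with ring A trans to the aryloxy group.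

Step 7
Reactants: 11 (E)-ester
Product: 12 (E)-3-ArA-2-(ArB-oxy)prop-2-en-1-ol
Conditions: iBu2AlH (2.5 equiv), CH2Cl2, −78 → 0 °C; aq. potassium sodium tartrate
Reagents that add atoms: none
Why: Ester reduction by an aluminium hydride, which stops at the allylic alcohol without conjugate reduction and leaves the alkene geometry, the silyl ether and the benzyl ether untouched.

Step 8
Reactants: 12 (E)-allyl alcohol
Product: 13 (E)-3-ArA-2-(ArB-oxy)prop-2-enyl dimethylsilyl ether
Conditions: (HMe2Si)2NH (2 equiv), neat, rt → 40 °C; volatiles removed in vacuo; used crude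
Reagents that add atoms: 1,1,3,3-tetramethyldisilazane, C[SiH](C)N[SiH](C)C
Why: O-silylation of the primary allylic alcohol by a disilazane; ammonia is the only by-product, so the moisture-sensitive Si–H ether is obtained without aqueous work-up and free of chloride, which would bind the cationic rhodium of the next step.

Step 9
Reactants: 13 hydrosilyl ether
Product: 14 (3R,4R)-3-ArA-4-(ArB-oxy)-2,2-dimethyl-1-oxa-2-silacyclopentane (aryl and aryloxy cis on the ring)
Conditions: [Rh(BINAP)(acetone)2]BF4 (5 mol%, enantiomer giving (3R,4R)-14; from [Rh(nbd)(BINAP)]BF4 and H2), acetone, 25 → 50 °C, Ar; concentrated and used directly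
Reagents that add atoms: none
Why: Proposed new method: the cationic monovalent rhodium centre adds oxidatively to the Si–H bond, the tethered C7=C8 alkene coordinates to the resulting trivalent rhodium silyl hydride, and migratory insertion followed by reductive elimination places silicon on C7 and hydrogen on C8 from the same face. The closest known reactions are the [Rh(diphosphine)]+-catalysed enantioselective cyclisation of 3-arylallyl hydrosilyl ethers and the platinum-catalysed tethered hydrosilylation of 2-alkoxyallyl silyl ethers; new here is a trisubstituted, 2-aryloxy-substituted alkene under the chiral rhodium catalyst. The oxasilolane closes in the 5-endo-trig mode (Si to C7), the 4-exo alternative (Si to C8) being disfavoured by the strain of an oxasiletane and by the fully substituted, oxygen-bearing C8. C7 is controlled by the alkene face that the C2-symmetric BINAP pocket selects, and C8 by syn addition across the fixed (E) double bond, so that ring A cis to the CH2O arm becomes the cis-3,4-disubstituted ring, which is the threo (7R,8R) pair. The step needs regio-, diastereo- and enantioselectivity: the short O9 tether and the styrene-like polarisation of C7 secure the first, stereospecific syn delivery the second and the ligand the third, and the benzyl and triisopropylsilyl ethers offer no competing Si–H-reactive or strongly coordinating group. The open questions are the lower reactivity of a hindered enol ether and the stability of an alkylrhodium intermediate that carries the aryloxide on the neighbouring carbon.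

Step 10
Reactants: 14 oxasilolane
Product: 15 (1R,2R)-1-ArA-2-(ArB-oxy)propane-1,3-diol
Conditions: 30% H2O2, KF, KHCO3, THF/MeOH (1:1), 0 °C
Reagents that add atoms: hydrogen peroxide, OO
Why: Tamao oxidation; hydroperoxide adds to the fluoride-activated alkoxysilane and C7 migrates from silicon to oxygen with retention, so the (7R,8R) configuration is carried into the diol, while low temperature and the hydrogencarbonate buffer should hold back loss of the C8 aryloxide.

Step 11
Reactants: 15 silyl-protected diol
Product: 16 (1R,2R)-1-ArA-2-[4-(3-hydroxypropyl)-2,6-dimethoxyphenoxy]propane-1,3-diol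
Conditions: Bu4NF, THF, 0 °C → rt
Reagents that add atoms: none
Why: Fluoride-induced cleavage of the silyl ether, driven by the strength of the Si–F bond; the benzyl ether, the alkyl aryl ether and both stereocentres are inert to it.

Step 12
Reactants: 16 benzyl-protected triol
Product: 17 target, (1R,2R)-1-(4-hydroxy-3,5-dimethoxyphenyl)-2-[4-(3-hydroxypropyl)-2,6-dimethoxyphenoxy]propane-1,3-diol
Conditions: H2 (1 atm), 10% Pd/C, EtOAc/MeOH, rt
Reagents that add atoms: none
Why: Hydrogenolysis of the aryl benzyl ether on palladium; under neutral conditions at atmospheric pressure the secondary benzylic C7–OH and the C8–O–aryl bond should be cleaved far more slowly, and no stereocentre is touched.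

Compound list
1 | 4-allyl-2,6-dimethoxyphenol | C=CCc1cc(OC)c(O)c(OC)c1 | starting material
2 | 9-{3-[4-(9-borabicyclo[3.3.1]nonan-9-yloxy)-3,5-dimethoxyphenyl]propyl}-9-borabicyclo[3.3.1]nonane (formed in the flask, not isolated) | COc1cc(CCCB2C3CCCC2CCC3)cc(OC)c1OB1C2CCCC1CCC2 | intermediate
3 | dihydrosinapyl alcohol, 4-(3-hydroxypropyl)-2,6-dimethoxyphenol | OCCCc1cc(OC)c(O)c(OC)c1 | intermediate
4 | 2,6-dimethoxy-4-[3-(triisopropylsilyloxy)propyl]phenol (ArB–OH) | CC(C)[Si](OCCCc1cc(OC)c(O)c(OC)c1)(C(C)C)C(C)C | intermediate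
5 | methyl bis(2,2,2-trifluoroethyl)phosphonoacetate | COC(=O)CP(=O)(OCC(F)(F)F)OCC(F)(F)F | starting material
6 | methyl 2-diazo-2-[bis(2,2,2-trifluoroethoxy)phosphoryl]acetate | COC(=O)C(=[N+]=[N-])P(=O)(OCC(F)(F)F)OCC(F)(F)F | intermediate
7 | methyl 2-(ArB-oxy)-2-[bis(2,2,2-trifluoroethoxy)phosphoryl]acetate, racemic | COC(=O)C(Oc1c(OC)cc(CCCO[Si](C(C)C)(C(C)C)C(C)C)cc1OC)P(=O)(OCC(F)(F)F)OCC(F)(F)F | intermediate
8 | syringaldehyde | COc1cc(C=O)cc(OC)c1O | starting material
9 | 4-benzyloxy-3,5-dimethoxybenzaldehyde (ArA–CHO) | COc1cc(C=O)cc(OC)c1OCc1ccccc1 | intermediate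
10 | potassium salt of the C2 carbanion of 7 (formed in the flask, not isolated) | [K+].COC(=O)[C-](Oc1c(OC)cc(CCCO[Si](C(C)C)(C(C)C)C(C)C)cc1OC)P(=O)(OCC(F)(F)F)OCC(F)(F)F | intermediate
11 | methyl (E)-3-ArA-2-(ArB-oxy)prop-2-enoate (ring A cis to the ester) | COc1cc(/C=C(/Oc2c(OC)cc(CCCO[Si](C(C)C)(C(C)C)C(C)C)cc2OC)C(=O)OC)cc(OC)c1OCc1ccccc1 | intermediate
12 | (E)-3-ArA-2-(ArB-oxy)prop-2-en-1-ol | COc1cc(/C=C(/Oc2c(OC)cc(CCCO[Si](C(C)C)(C(C)C)C(C)C)cc2OC)CO)cc(OC)c1OCc1ccccc1 | intermediate
13 | (E)-3-ArA-2-(ArB-oxy)prop-2-enyl dimethylsilyl ether | COc1cc(/C=C(/Oc2c(OC)cc(CCCO[Si](C(C)C)(C(C)C)C(C)C)cc2OC)CO[SiH](C)C)cc(OC)c1OCc1ccccc1 | intermediate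
14 | (3R,4R)-3-ArA-4-(ArB-oxy)-2,2-dimethyl-1-oxa-2-silacyclopentane | COc1cc([C@@H]2[C@H](Oc3c(OC)cc(CCCO[Si](C(C)C)(C(C)C)C(C)C)cc3OC)CO[Si]2(C)C)cc(OC)c1OCc1ccccc1 | intermediate
15 | (1R,2R)-1-ArA-2-(ArB-oxy)propane-1,3-diol | COc1cc([C@@H](O)[C@@H](CO)Oc2c(OC)cc(CCCO[Si](C(C)C)(C(C)C)C(C)C)cc2OC)cc(OC)c1OCc1ccccc1 | intermediate
16 | (1R,2R)-1-ArA-2-[4-(3-hydroxypropyl)-2,6-dimethoxyphenoxy]propane-1,3-diol | COc1cc([C@@H](O)[C@@H](CO)Oc2c(OC)cc(CCCO)cc2OC)cc(OC)c1OCc1ccccc1 | intermediate
17 | (1R,2R)-1-(4-hydroxy-3,5-dimethoxyphenyl)-2-[4-(3-hydroxypropyl)-2,6-dimethoxyphenoxy]propane-1,3-diol | COc1cc([C@@H](O)[C@@H](CO)Oc2c(OC)cc(CCCO)cc2OC)cc(OC)c1O | target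

Total step count: 12. Longest linear sequence: 10 steps (steps 1, 2, 4, 6, 7, 8, 9, 10, 11, 12, from compound 1).

Steps most likely to fail

Step 9 (the step that goes beyond precedent). The hindered trisubstituted enol ether may not insert, an alkylrhodium intermediate may expel the C8 aryloxide, reversible hydride insertion may move or isomerise the double bond, or face discrimination may be weak. The fallback uses known auxiliary chemistry with no alkene; it sets out from phenol 4 and aldehyde 9 and comes back at diol 15. Phenol 4 is alkylated with bromoacetic acid (NaH, THF) to the aryloxyacetic acid F1. Its mixed pivalic anhydride (pivaloyl chloride, Et3N) acylates lithiated (S)-4-benzyl-2-oxazolidinone (BuLi, THF, −78 °C) to give the N-acyl oxazolidinone F2. The dibutylboron (Z)-enolate of F2 (Bu2BOTf, iPr2NEt, CH2Cl2, −78 °C) adds to 9 through a chair transition state to give the Evans syn aldol adduct F3, which already has the 7R,8R arrangement. LiBH4 (THF, H2O, 0 °C) then removes the auxiliary and delivers 15, after which steps 11 and 12 follow unchanged.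

Step 10. Fluoride-activated silicon may lose the C8 aryloxide by β-elimination, or the benzylic C–Si bond may be protonated, before the shift of C7 to oxygen takes place. The fallback reaches 15 without any C–Si bond; it sets out from phenol 4 and aldehyde 9 and comes back at 15.
- Phenol 4 with methyl bromoacetate (K2CO3, acetone) gives the methyl aryloxyacetate F4.
- Its lithium enolate (LiN(iPr)2, THF, −78 °C) adds to 9 to give the β-hydroxy ester F5 as a mixture of stereoisomers.
- Dess–Martin periodinane converts F5 into the β-keto ester F6, whose C8 centre racemises readily.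
- Asymmetric transfer hydrogenation with dynamic kinetic resolution (RuCl[(S,S)-TsDPEN](p-cymene), HCO2H/Et3N, 30 °C) should give the syn (2S,3R) hydroxy ester F7. This rests on the behaviour of α-alkoxy β-keto esters, and (S,S) is the ligand enantiomer that the aryl ketone model assigns to the 7R carbinol.
- LiBH4 (THF, 0 °C) reduces the ester of F7 to give 15.

Step 6. The bulky aryloxy group on the phosphonate carbon may erode the kinetic preference of the olefination, so that much of the material takes the geometry with ring A cis to the aryloxy group, which would feed the erythro series in step 9. The fallback corrects geometry after the olefination instead of during it; it sets out from 7 and 9 and comes back at 11. The (Z)-ester F8 formed from 7 and 9 is separated from 11 by chromatography. It is then subjected to triplet-sensitised geometric isomerisation (Ir(ppy)3, 450 nm light, MeCN, rt). Energy transfer excites the planar, fully conjugated isomer preferentially and should therefore enrich the twisted isomer that has ring A cis to the ester, which is 11. Remaining F8 is separated and recycled.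

Further compounds
F1 | step 9 | 2-{2,6-dimethoxy-4-[3-(triisopropylsilyloxy)propyl]phenoxy}acetic acid | OC(=O)COc1c(OC)cc(CCCO[Si](C(C)C)(C(C)C)C(C)C)cc1OC
F2 | step 9 | (S)-4-benzyl-3-(2-{2,6-dimethoxy-4-[3-(triisopropylsilyloxy)propyl]phenoxy}acetyl)oxazolidin-2-one | O=C(COc1c(OC)cc(CCCO[Si](C(C)C)(C(C)C)C(C)C)cc1OC)N1[C@@H](Cc2ccccc2)COC1=O
F3 | step 9 | (S)-4-benzyl-3-[(2S,3R)-3-(4-benzyloxy-3,5-dimethoxyphenyl)-2-{2,6-dimethoxy-4-[3-(triisopropylsilyloxy)propyl]phenoxy}-3-hydroxypropanoyl]oxazolidin-2-one | O=C([C@@H](Oc1c(OC)cc(CCCO[Si](C(C)C)(C(C)C)C(C)C)cc1OC)[C@H](O)c1cc(OC)c(OCc2ccccc2)c(OC)c1)N1[C@@H](Cc2ccccc2)COC1=O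
F4 | step 10 | methyl 2-{2,6-dimethoxy-4-[3-(triisopropylsilyloxy)propyl]phenoxy}acetate | COC(=O)COc1c(OC)cc(CCCO[Si](C(C)C)(C(C)C)C(C)C)cc1OC
F5 | step 10 | methyl 3-(4-benzyloxy-3,5-dimethoxyphenyl)-2-{2,6-dimethoxy-4-[3-(triisopropylsilyloxy)propyl]phenoxy}-3-hydroxypropanoate, mixture of stereoisomers | COC(=O)C(Oc1c(OC)cc(CCCO[Si](C(C)C)(C(C)C)C(C)C)cc1OC)C(O)c1cc(OC)c(OCc2ccccc2)c(OC)c1
F6 | step 10 | methyl 3-(4-benzyloxy-3,5-dimethoxyphenyl)-2-{2,6-dimethoxy-4-[3-(triisopropylsilyloxy)propyl]phenoxy}-3-oxopropanoate, racemic | COC(=O)C(Oc1c(OC)cc(CCCO[Si](C(C)C)(C(C)C)C(C)C)cc1OC)C(=O)c1cc(OC)c(OCc2ccccc2)c(OC)c1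
F7 | step 10 | methyl (2S,3R)-3-(4-benzyloxy-3,5-dimethoxyphenyl)-2-{2,6-dimethoxy-4-[3-(triisopropylsilyloxy)propyl]phenoxy}-3-hydroxypropanoate | COC(=O)[C@@H](Oc1c(OC)cc(CCCO[Si](C(C)C)(C(C)C)C(C)C)cc1OC)[C@H](O)c1cc(OC)c(OCc2ccccc2)c(OC)c1
F8 | step 6 | methyl (Z)-3-(4-benzyloxy-3,5-dimethoxyphenyl)-2-{2,6-dimethoxy-4-[3-(triisopropylsilyloxy)propyl]phenoxy}prop-2-enoate | COc1cc(/C=C(\Oc2c(OC)cc(CCCO[Si](C(C)C)(C(C)C)C(C)C)cc2OC)C(=O)OC)cc(OC)c1OCc1ccccc1
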